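**Retrosynthetic overview**

- The CMe2OH group on C2' is read as a hydrated isopropenyl group, so the target comes from the 2-isopropenyl dihydrofuran by a late Markovnikov hydration.
- Feature: C3, the only CH of ring A, lies between the oxygen-bearing carbons C2 and C4 and is the carbon nucleophile of a cyclic 1,3-dione; C2' of ring B is then an allylic O–CH carbon. Ring B (O–C2'–C3', fused at C3–C4) is therefore cut at C3–C3' and O–C2', giving the gem-diprenyl acyl trione and a racemic isoprene-derived C5 bis-electrophile, joined in one palladium pi-allyl annulation.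
- Ring A is the ring of phloroglucinol: Friedel–Crafts isovalerylation, then dearomatising double prenylation at one ring carbon (C1).
- The C5 dicarbonate is built from a silyl-protected hydroxyacetone and a vinyl Grignard reagent; the tertiary carbonate is installed before the primary one, so that no tertiary alkoxide ever sits next to a carbonate (which would close to a cyclic carbonate).
- Ring order: ring A from the aromatic starting material, ring B in the key step, hydration last.

Key step: step 6

Ring A numbering used below: C1 = quaternary carbon with two prenyl groups, C2 = ring carbonyl, C3 = the ring CH, C4 = carbon bonded to the ring B oxygen, C5 = acyl-bearing carbon, C6 = enol carbon.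

Remark: trione 6 and its descendants are written as one enol tautomer; the tautomers interconvert.

Remark (assumption): the (R,R) antipode of the ligand is written for step 6. The sense of induction is to be confirmed in a first run; the mirror-image ligand, equally available, would be taken if (S) should result.

**Step 1**
Reactants: 1 phloroglucinol; 2 3-methylbutanoyl chloride
Product: 3 1-(2,4,6-trihydroxyphenyl)-3-methylbutan-1-one (phlorisovalerophenone)
Conditions: AlCl3 (4 equiv), PhNO2–CH2Cl2, 0 °C → 45 °C; ice, aq HCl
Reagents that add atoms: none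
Why: Friedel–Crafts C-acylation of the electron-rich arene should stop after one acyl group, because the aluminium-bound aryl ketone is deactivated; no stereocentre is formed.

**Step 2**
Reactants: 3 phlorisovalerophenone; 4 prenyl bromide (1-bromo-3-methylbut-2-ene)
Product: 6 2-(3-methylbutanoyl)-4,4-bis(3-methylbut-2-enyl)cyclohexane-1,3,5-trione (enol form), via monoprenyl ketone 5 (not isolated)
Conditions: KOH (aq), 4 (2.1 equiv in all, slow addition), 0 °C; aq HCl to pH 2; chromatography
Reagents that add atoms: prenyl bromide (second equivalent), CC(C)=CCBr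
Why: Base-mediated dearomatising C-allylation of an acylphloroglucinolate is a known mode: the first equivalent of 4 gives the 3-prenyl ketone 5, whose anion is expected to take the second equivalent at the same ring carbon, which puts both prenyl groups on C1 and leaves C3 as the last ring CH; the aromatic 3,5-diprenyl isomer and triprenylated material are expected as by-products and are removed on silica, and no stereocentre is formed.

**Step 3**
Reactants: 7 1-[(tert-butyldimethylsilyl)oxy]propan-2-one; 8 vinylmagnesium bromide
Product: 10 rac-1-[(tert-butyldimethylsilyl)oxy]-2-methylbut-3-en-2-yl methyl carbonate, via magnesium alkoxide 9 (not isolated)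
Conditions: 8 (1.2 equiv), THF, −78 → 0 °C; then ClCO2Me (1.5 equiv), 0 °C → rt
Reagents that add atoms: methyl chloroformate, COC(=O)Cl
Why: Grignard 1,2-addition to the ketone followed by O-acylation of the tertiary magnesium alkoxide in the same flask; the silylated primary oxygen offers no acyl group for the alkoxide to attack, and the stereocentre is formed racemic on purpose because the later ionisation erases it.

**Step 4**
Reactants: 10 rac-1-[(tert-butyldimethylsilyl)oxy]-2-methylbut-3-en-2-yl methyl carbonate
Product: 11 rac-1-hydroxy-2-methylbut-3-en-2-yl methyl carbonate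
Conditions: HF·pyridine, pyridine, THF, 0 °C; used at once
Reagents that add atoms: none
Why: Fluoride desilylation of a primary silyl ether under acidic conditions generates no alkoxide, so the tertiary carbonate should neither migrate nor close to the five-membered cyclic carbonate.

**Step 5**
Reactants: 11 rac-1-hydroxy-2-methylbut-3-en-2-yl methyl carbonate
Product: 12 rac-2-methylbut-3-ene-1,2-diyl dimethyl dicarbonate
Conditions: ClCO2Me (1.3 equiv), pyridine, CH2Cl2, 0 °C
Reagents that add atoms: methyl chloroformate, COC(=O)Cl
Why: Pyridine-mediated O-acylation of a primary alcohol by a chloroformate is fast at 0 °C and should outrun attack of the hydroxyl group on the neighbouring carbonate.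

**Step 6**
Reactants: 6 2-(3-methylbutanoyl)-4,4-bis(3-methylbut-2-enyl)cyclohexane-1,3,5-trione; 12 rac-2-methylbut-3-ene-1,2-diyl dimethyl dicarbonate
Product: 14 (2R)-6-hydroxy-7-(3-methylbutanoyl)-5,5-bis(3-methylbut-2-en-1-yl)-2-(prop-1-en-2-yl)-2,3-dihydro-1-benzofuran-4(5H)-one, via allylic carbonate 13 (not isolated)
Conditions: 12 (1.2 equiv), Pd2(dba)3·CHCl3 (2.5 mol %), N,N'-[(1R,2R)-cyclohexane-1,2-diyl]bis[2-(diphenylphosphanyl)benzamide] (the (R,R)-DACH-phenyl bisphosphine, 7.5 mol %), degassed CH2Cl2 (0.05 M), rt
Reagents that add atoms: none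
Why: Zerovalent palladium ionises the tertiary carbonate of 12, its only allylic C–O bond, and the soft carbon C3 of the anion of 6 attacks the unsubstituted CH2 terminus of the pi-allyl (Tsuji–Trost allylation), which forms C3–C3' and gives the (E)-allylic carbonate 13, whose primary carbonate has thereby become allylic. A second ionisation gives a 2-methyl-substituted pi-allyl tethered to C3, and the enolate oxygen on C4 attacks its internal CH terminus, which forms O–C2' and closes ring B in the 5-exo mode, the alkene staying outside the ring as the isopropenyl group. The closest known reaction type is the palladium-catalysed asymmetric (3+2) annulation of cyclic 1,3-diketones with butenediyl dicarbonates to 2-vinyl-2,3-dihydrofurans, together with the asymmetric pi-allyl O-cyclisation of phenols to 2-isopropenyl-2,3-dihydrobenzofurans. C2' is set by the chiral bisphosphine: the two faces of the second pi-allyl exchange by π–σ–π through the CH2 terminus faster than the ring closes, so both enantiomers of 12 should be funnelled to (R) (dynamic kinetic asymmetric transformation). The step needs linear C-attack in the first alkylation, secured by the fully substituted other terminus and by the reversibility of O-allylation under palladium, and it needs closure through the C4 oxygen and not the C2 oxygen, expected because the C2 oxygen is flanked by the quaternary C1 with its two prenyl groups; this is to be checked by HMBC on 14. The acidic trione needs no base beyond the methoxide that each carbonate releases together with CO2.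

**Step 7**
Reactants: 14 (2R)-isopropenyl dihydrobenzofuranone
Product: 15 (2R)-6-hydroxy-2-(2-hydroxypropan-2-yl)-7-(3-methylbutanoyl)-5,5-bis(3-methylbut-2-en-1-yl)-2,3-dihydro-1-benzofuran-4(5H)-one
Conditions: Co(acac)2 (20 mol %), PhSiH3 (2 equiv), O2 (1 atm), THF, 0 °C → rt, stopped when 14 is consumed; aqueous work-up
Reagents that add atoms: dioxygen, O=O
Why: Mukaiyama hydration: hydrogen-atom transfer from a cobalt hydride to the unhindered 1,1-disubstituted alkene gives a tertiary radical that is trapped by O2 and reduced to the tertiary alcohol; this alkene should react faster than the two trisubstituted prenyl alkenes, and C2' is not touched.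

**Compound list**

1 | phloroglucinol | Oc1cc(O)cc(O)c1 | starting material
2 | 3-methylbutanoyl chloride | CC(C)CC(=O)Cl | starting material
3 | 1-(2,4,6-trihydroxyphenyl)-3-methylbutan-1-one | CC(C)CC(=O)c1c(O)cc(O)cc1O | intermediate
4 | prenyl bromide (1-bromo-3-methylbut-2-ene) | CC(C)=CCBr | starting material
5 | 3-methyl-1-[2,4,6-trihydroxy-3-(3-methylbut-2-enyl)phenyl]butan-1-one (monoprenyl ketone) | CC(C)CC(=O)c1c(O)cc(O)c(CC=C(C)C)c1O | intermediate (not isolated)
6 | 2-(3-methylbutanoyl)-4,4-bis(3-methylbut-2-enyl)cyclohexane-1,3,5-trione, enol form | CC(C)=CCC1(CC=C(C)C)C(=O)C=C(O)C(C(=O)CC(C)C)=C1O | intermediate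
7 | 1-[(tert-butyldimethylsilyl)oxy]propan-2-one | CC(=O)CO[Si](C)(C)C(C)(C)C | starting material
8 | vinylmagnesium bromide | C=C[Mg]Br | starting material
9 | bromomagnesium rac-1-[(tert-butyldimethylsilyl)oxy]-2-methylbut-3-en-2-olate | C=CC(C)(CO[Si](C)(C)C(C)(C)C)O[Mg]Br | intermediate (not isolated)
10 | rac-1-[(tert-butyldimethylsilyl)oxy]-2-methylbut-3-en-2-yl methyl carbonate | COC(=O)OC(C)(C=C)CO[Si](C)(C)C(C)(C)C | intermediate
11 | rac-1-hydroxy-2-methylbut-3-en-2-yl methyl carbonate | COC(=O)OC(C)(C=C)CO | intermediate
12 | rac-2-methylbut-3-ene-1,2-diyl dimethyl dicarbonate | COC(=O)OCC(C)(OC(=O)OC)C=C | intermediate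
13 | 6-[(2E)-4-(methoxycarbonyloxy)-3-methylbut-2-enyl]-2-(3-methylbutanoyl)-4,4-bis(3-methylbut-2-enyl)cyclohexane-1,3,5-trione, enol form | CC(C)=CCC1(CC=C(C)C)C(=O)C(C/C=C(\C)COC(=O)OC)=C(O)C(C(=O)CC(C)C)=C1O | intermediate (not isolated)
14 | (2R)-6-hydroxy-7-(3-methylbutanoyl)-5,5-bis(3-methylbut-2-en-1-yl)-2-(prop-1-en-2-yl)-2,3-dihydro-1-benzofuran-4(5H)-one | CC(C)=CCC1(CC=C(C)C)C(=O)C2=C(O[C@@H](C(C)=C)C2)C(C(=O)CC(C)C)=C1O | intermediate
15 | (2R)-6-hydroxy-2-(2-hydroxypropan-2-yl)-7-(3-methylbutanoyl)-5,5-bis(3-methylbut-2-en-1-yl)-2,3-dihydro-1-benzofuran-4(5H)-one | CC(C)=CCC1(CC=C(C)C)C(=O)C2=C(O[C@@H](C(C)(C)O)C2)C(C(=O)CC(C)C)=C1O | target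

**Step count**

Total: 7 steps. Longest linear sequence: 5 steps (steps 3, 4, 5, 6, 7); the trione branch is 4 steps (1, 2, 6, 7).

**Steps most likely to fail**

1. Step 6. The cascade may be diverted before the stereodefining ring closure: attack of C3 on the substituted terminus of the first pi-allyl, loss of a β-hydrogen from that tertiary pi-allyl to a diene, or formation of the (Z)-alkene, which would feed the wrong pi-allyl geometry to the cyclisation and lower the facial selectivity. Ring closure through the C2 oxygen is the second danger. The fallback separates the two bond formations. It sets out from 6. Commercial 2-methyl-2-vinyloxirane is opened with TiCl4 (CH2Cl2, −78 °C) to (E)-4-chloro-2-methylbut-2-en-1-ol F1, which is acylated (ClCO2Me, pyridine, 0 °C) to (E)-4-chloro-2-methylbut-2-en-1-yl methyl carbonate F2. The sodium salt of 6 (NaOMe 1.0 equiv, MeOH, NaI cat., 0 °C; no free methoxide is left to cleave the carbonate) is C-alkylated at C3 by F2, the same SN2 allylation that installs the prenyl groups, and gives 13 as an isolated, geometrically pure compound. Only the precedented asymmetric pi-allyl O-cyclisation is then left to palladium (Pd2(dba)3·CHCl3, the same ligand, AcOH 1 equiv, CH2Cl2, rt), and the route is rejoined at 14. The choice of oxygen and the enantioselectivity can then be studied on one defined substrate.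

2. Step 2. The second prenylation may go to the free ring carbon and give the aromatic 3,5-diprenyl isomer, and a third alkylation may follow. The fallback blocks that carbon. It sets out from 2: Friedel–Crafts acylation (AlCl3, PhNO2–CH2Cl2) of commercial methyl 2,4,6-trihydroxybenzoate gives methyl 2,4,6-trihydroxy-3-(3-methylbutanoyl)benzoate F3, whose single free ring carbon must take both prenyl groups (4, 2 equiv, aq KOH, 0 °C), giving methyl 2,4-dihydroxy-3-(3-methylbutanoyl)-5,5-bis(3-methylbut-2-en-1-yl)-6-oxocyclohexa-1,3-diene-1-carboxylate F4. Saponification (LiOH, aq THF, 40 °C) and acidification let the vinylogous β-keto acid lose CO2, and the route is rejoined at 6.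

3. Step 7. Hydrogen-atom transfer may also reach the two prenyl alkenes, which give tertiary radicals as well, so that over-hydration competes. The fallback carries allyl groups in place of prenyl groups through the annulation and hydration and makes the prenyl alkenes last. It sets out from 3: allyl bromide (2 equiv, aq KOH, 0 °C) gives 2-(3-methylbutanoyl)-4,4-di(prop-2-en-1-yl)cyclohexane-1,3,5-trione F5. Annulation with 12 under the conditions of step 6 gives (2R)-6-hydroxy-7-(3-methylbutanoyl)-5,5-di(prop-2-en-1-yl)-2-(prop-1-en-2-yl)-2,3-dihydro-1-benzofuran-4(5H)-one F6. Mukaiyama hydration (Co(acac)2, PhSiH3, O2, THF) gives (2R)-6-hydroxy-2-(2-hydroxypropan-2-yl)-7-(3-methylbutanoyl)-5,5-di(prop-2-en-1-yl)-2,3-dihydro-1-benzofuran-4(5H)-one F7; monosubstituted alkenes give only secondary radicals and should be hydrated more slowly than the 1,1-disubstituted one. Cross-metathesis of both allyl groups with 2-methylbut-2-ene (second-generation Grubbs catalyst, 40 °C) rejoins the route at 15.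

**Further compounds**

F1 | step 6 | (E)-4-chloro-2-methylbut-2-en-1-ol | OC/C(C)=C/CCl
F2 | step 6 | (E)-4-chloro-2-methylbut-2-en-1-yl methyl carbonate | COC(=O)OC/C(C)=C/CCl
F3 | step 2 | methyl 2,4,6-trihydroxy-3-(3-methylbutanoyl)benzoate | COC(=O)c1c(O)c(C(=O)CC(C)C)c(O)cc1O
F4 | step 2 | methyl 2,4-dihydroxy-3-(3-methylbutanoyl)-5,5-bis(3-methylbut-2-en-1-yl)-6-oxocyclohexa-1,3-diene-1-carboxylate | CC(C)=CCC1(CC=C(C)C)C(=O)C(C(=O)OC)=C(O)C(C(=O)CC(C)C)=C1O
F5 | step 7 | 2-(3-methylbutanoyl)-4,4-di(prop-2-en-1-yl)cyclohexane-1,3,5-trione, enol form | C=CCC1(CC=C)C(=O)C=C(O)C(C(=O)CC(C)C)=C1O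
F6 | step 7 | (2R)-6-hydroxy-7-(3-methylbutanoyl)-5,5-di(prop-2-en-1-yl)-2-(prop-1-en-2-yl)-2,3-dihydro-1-benzofuran-4(5H)-one | C=CCC1(CC=C)C(=O)C2=C(O[C@@H](C(C)=C)C2)C(C(=O)CC(C)C)=C1O
F7 | step 7 | (2R)-6-hydroxy-2-(2-hydroxypropan-2-yl)-7-(3-methylbutanoyl)-5,5-di(prop-2-en-1-yl)-2,3-dihydro-1-benzofuran-4(5H)-one | C=CCC1(CC=C)C(=O)C2=C(O[C@@H](C(C)(C)O)C2)C(C(=O)CC(C)C)=C1O
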